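**Assumptions (one line each)**
- (+)-Aromadendrin, (2R,3R)-dihydrokaempferol, is purchasable as the natural isomer. Its C2 and C3 centres are the only stereocentres, and no step touches them.
- In 5,7-dihydroxychromanones, kinetic electrophilic substitution (NBS) occurs mainly at C8. A 6-Br or 6,8-diBr by-product is removed by chromatography.

**Target check.** The SMILES is 6-(4-hydroxybenzyl)-5,7,4'-trihydroxy-3-hydroxyflavanone (6-(4-hydroxybenzyl)aromadendrin). By CIP, C2 = R and C3 = R (2,3-trans), the same as natural aromadendrin.

## Retrosynthetic overview
1. Disconnect the C6–CH2Ar bond. It is formed by trapping a photogenerated p-quinone methide (from 4-hydroxybenzyl alcohol) with the electron-rich A-ring C6.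
2. A removable C8 bromide blocks the more reactive C8 site. This forces C6 selectivity and prevents 6,8-dibenzylation.
3. The C8 bromide is installed on (2R,3R)-aromadendrin, which already supplies the chromanone ring and both stereocentres. No ring is formed in the route.
4. Order of events: C8 block, then C6 benzylation, then hydrodebromination.

## Forward route

**Step 1**
Reactants: 1 (2R,3R)-aromadendrin; 2 N-bromosuccinimide
Product: 3 (2R,3R)-8-bromoaromadendrin
Conditions: NBS (1.0 equiv), MeCN, –20 → 0 °C, 1 h, dark
Reagents that add atoms: NBS, O=C1CCC(=O)N1Br (adds Br)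
Why: Electrophilic aromatic bromination goes at the most nucleophilic A-ring carbon, C8, under kinetic control. The neutral, cold conditions leave the C2/C3 centres and the C3-OH untouched.

**Step 2**
Reactants: 3 8-bromoaromadendrin; 4 4-hydroxybenzyl alcohol
Product: 5 (2R,3R)-8-bromo-6-(4-hydroxybenzyl)aromadendrin
Conditions: 3 (1 equiv), 4 (2.5 equiv), MeCN/H2O 9:1, N2, hν (300 nm, Rayonet), 25 °C, 6 h
Reagents that add atoms: 4-hydroxybenzyl alcohol, OCc1ccc(O)cc1 (adds the C7H7O 4-hydroxybenzyl group; OH leaves as water)
Why: Proposed new method: Excited 4-hydroxybenzyl alcohol undergoes photodehydration (excited-state phenol-to-solvent proton transfer with loss of hydroxide) to give p-quinone methide. This is the known photosolvolysis of p-hydroxybenzyl alcohols.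
- The quinone methide is an exocyclic Michael acceptor, and the electron-rich, 7-OH-activated C6 of 3 adds to it (Friedel–Crafts/Michael-type C-alkylation), then rearomatises.
- Nothing like this has been shown for intermolecular C-benzylation of an unprotected polyphenolic flavanonol.
- Water captures the quinone methide reversibly, returning 4, so excess 4 is used.
- C8 is blocked, so C6 is the only free A-ring position. The conditions are neutral, so C2/C3 do not epimerise or ring-open.
- The 5-OH···O=C hydrogen bond gives fast excited-state deactivation, which protects the chromanone chromophore.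

**Step 3**
Reactants: 5 8-bromo-6-(4-hydroxybenzyl)aromadendrin
Product: 6 Gericudranin E
Conditions: H2 (1 atm), 10% Pd/C, NaOAc (1.2 equiv), EtOH/EtOAc 1:1, 25 °C, 3 h
Reagents that add atoms: none (H2 adds only hydrogen; Pd/C is the catalyst, NaOAc the HBr scavenger)
Why: Pd-catalysed hydrogenolysis of the aryl C–Br bond is chemoselective. The diarylmethane, aryl ketone, phenols and C3-OH survive. NaOAc buffers the HBr released so the trans-2,3 centres are not epimerised.

**Atom check**
- 1 (C15H12O6) + Br → 3 (C15H11BrO6).
- 3 + C7H8O2 − H2O → 5 (C22H17BrO7).
- 5 + H2 − HBr → 6 (C22H18O7), which matches the target formula.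

**Stereocentres.** Both centres (2R,3R) come from 1 and are untouched in all three steps.

## Compound list
1 | (2R,3R)-aromadendrin | O=C1c2c(O)cc(O)cc2O[C@H](c2ccc(O)cc2)[C@H]1O | starting material
2 | N-bromosuccinimide | O=C1CCC(=O)N1Br | reagent (starting material)
3 | (2R,3R)-8-bromoaromadendrin | O=C1c2c(O)cc(O)c(Br)c2O[C@H](c2ccc(O)cc2)[C@H]1O | intermediate
4 | 4-hydroxybenzyl alcohol | OCc1ccc(O)cc1 | starting material
5 | (2R,3R)-8-bromo-6-(4-hydroxybenzyl)aromadendrin | O=C1c2c(O)c(Cc3ccc(O)cc3)c(O)c(Br)c2O[C@H](c2ccc(O)cc2)[C@H]1O | intermediate
6 | Gericudranin E | O=C1c2c(cc(O)c(Cc3ccc(O)cc3)c2O)O[C@H](c2ccc(O)cc2)[C@H]1O | target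

**Total steps:** 3. **Longest linear sequence:** 3.

## Three steps most likely to fail
1. **Step 2 (proposed new photochemical benzylation).** The flavanonol absorbs most of the light and may act as an inner filter. The quinone methide may be lost to water or to oligomerisation, and Ar–Br photolysis may compete.
   - Fallback (known chemistry): iodinate C6 of 3 with NIS, then run a Pd-catalysed Suzuki–Miyaura benzylation with K[4-(MOMO)C6H4CH2BF3] (PdCl2(dppf), mild base). Remove the MOM group with mild acid, then continue to Step 3.
2. **Step 1 (C8 regioselectivity).** Bromination may give mixtures of 6-Br and 6,8-diBr.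
   - Fallback: drop the blocking group. Benzylate aromadendrin directly with a p-quinone methide from 4-hydroxybenzyl alcohol (thermal, acid-mediated Friedel–Crafts). Separate the 6- and 8-benzyl isomers by preparative HPLC and assign by HMBC.
3. **Step 3 (hydrodebromination).** Pd/H2 could cleave the benzylic C2–O1 bond or epimerise C2/C3.
   - Fallback: radical or photoredox hydrodebromination (e.g., Ir(ppy)3, Hantzsch ester, iPr2NEt, blue light; or (TMS)3SiH/AIBN). This avoids Pd-hydride and surface hydrogenolysis pathways.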